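## Retrosynthetic overview
1. Target ⇒ its 6,7‑di‑O‑methyl bis‑tert‑butyl ester by one BBr3 dealkylation. The C2 methyl ester is carried in from the start. (Locants: C1–C4, C4a, C8a = carbocycle; C2'–C6' = pyranone.)
2. The pyranone is the second ring formed. C3'–C4' and O1'–C2' come from a carbene‑bound azolium enolate and tert‑butyl 4‑ethoxy‑2‑oxobut‑3‑enoate, followed by loss of EtOH.
3. The carbocycle is the first ring formed. The key C1–C2 bond joins a carbene‑derived homoenolate (β‑carbon of a cinnamaldehyde) to the β‑carbon of a phosphonobutenedioate, so two acceptor carbons are joined. C3=C4 then closes by intramolecular HWE. The catalyst sets C1, and equilibration sets C2 trans.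
4. Lines 2 and 3 are one catalytic operation on 2‑formyl‑4,5‑dimethoxycinnamaldehyde, made by Heck reaction from 6‑bromoveratraldehyde. Each partner is one step from bulk chemicals.

Assumption: the target is (1R,2R), H‑1/H‑2 trans, as read from the SMILES. The triazolium salt has to leave the Si face of the enal β‑carbon open; its two enantiomers are equally available, and the first run settles the choice.

## Route

**Step 1**
Reactants: 1 2‑bromo‑4,5‑dimethoxybenzaldehyde; 2 acrolein diethyl acetal
Product: 4 (E)‑3‑(2‑formyl‑4,5‑dimethoxyphenyl)prop‑2‑enal, via Heck acetal 3 (not isolated)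
Conditions: Pd(OAc)2 (3 mol %), nBu4NOAc, K2CO3, KCl, DMF, 90 °C; then 2 M HCl, rt
Reagents that add atoms: water, O
Why: This is a Mizoroki–Heck reaction in which zerovalent palladium inserts into the formyl‑activated C–Br bond, syn‑insertion and β‑hydride elimination give only the E styrenyl acetal (which shields the enal from hot base), and the acid work‑up hydrolyses the acetal; no stereocentre is formed.

**Step 2**
Reactants: 5 methyl 2‑hydroxy‑2‑methoxyacetate; 6 tert‑butyl diethylphosphonoacetate
Product: 8 1‑tert‑butyl 4‑methyl 2‑(diethoxyphosphoryl)but‑2‑enedioate (E/Z mixture), via methyl glyoxylate 7 (not isolated)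
Conditions: piperidine (10 mol %), AcOH (20 mol %), toluene, Dean–Stark, reflux
Reagents that add atoms: none
Why: This is a Knoevenagel condensation in which the hemiacetal cracks to the very electrophilic aldehyde 7 and the buffered amine conditions (iminium/Mannich–elimination, no free alkoxide) dehydrate the adduct rather than expel phosphate, so phosphorus is retained; alkene geometry is irrelevant later.

**Step 3**
Reactants: 9 oxalyl chloride; 10 ethyl vinyl ether
Product: 12 tert‑butyl (E)‑4‑ethoxy‑2‑oxobut‑3‑enoate, via ethoxy‑oxobutenoyl chloride 11 (not isolated)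
Conditions: (COCl)2 (1.5 equiv), neat, 0 °C → rt, concentrate; then tBuOH, Et3N, CH2Cl2, 0 °C
Reagents that add atoms: tert‑butanol, CC(C)(C)O
Why: The enol ether is acylated at its β‑carbon and loses HCl (addition–elimination) to give the E push–pull enone acid chloride, whose acyl chloride is then esterified by tBuOH/Et3N; no stereocentre is formed.

**Step 4 (key step)**
Reactants: 4 (E)‑3‑(2‑formyl‑4,5‑dimethoxyphenyl)prop‑2‑enal; 8 1‑tert‑butyl 4‑methyl 2‑(diethoxyphosphoryl)but‑2‑enedioate; 12 tert‑butyl (E)‑4‑ethoxy‑2‑oxobut‑3‑enoate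
Product: 17 3‑tert‑butyl 2‑methyl (1R,2R)‑1‑[6‑(tert‑butoxycarbonyl)‑2‑oxo‑2H‑pyran‑3‑yl]‑6,7‑dimethoxy‑1,2‑dihydronaphthalene‑2,3‑dicarboxylate, via homoenolate 13 (not isolated), via Michael adduct 14 (not isolated), via azolium enolate 15 (not isolated), via ethoxydihydropyranone 16 (not isolated)
Conditions: cis‑2‑mesityl‑5a,10b‑dihydro‑4H,6H‑indeno[2,1‑b][1,2,4]triazolo[4,3‑d][1,4]oxazin‑2‑ium tetrafluoroborate (15 mol %, the enantiomer that gives (1R,2R)‑17), DBU (1.5 equiv), 4 Å MS, THF, 0 °C → rt; 4 added over 4 h to 8 (1.2 equiv) and 12 (2 equiv)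
Reagents that add atoms: none
Why: Proposed new method: the free carbene adds to the enal CHO of 4 to give homoenolate 13, whose normally electrophilic β‑carbon (C1) attacks, on the Si face left open by the indane wall, the equally electrophilic C2 of 8 (the only alkene carbon β to both P=O and CO2tBu, so regiochemistry and ester differentiation are built in), the phosphonate carbanion of 14 closes onto the ortho CHO by intramolecular Horner–Wadsworth–Emmons olefination (C3=C4), azolium enolate 15 undergoes an inverse‑demand oxodiene hetero‑Diels–Alder/lactonisation with 12 that releases the carbene, and DBU removes EtOH from 16 by E1cB and equilibrates the acidic C2–H to the more stable 1,2‑trans diester; the closest known reaction types are NHC‑homoenolate conjugate additions to nitroalkenes and enones, Michael/HWE annulations with 2‑phosphonoacrylates and NHC‑enolate oxodiene Diels–Alder reactions with unsaturated α‑keto esters, which have not yet been merged in one flask.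

**Step 5**
Reactants: 17 3‑tert‑butyl 2‑methyl (1R,2R)‑1‑[6‑(tert‑butoxycarbonyl)‑2‑oxo‑2H‑pyran‑3‑yl]‑6,7‑dimethoxy‑1,2‑dihydronaphthalene‑2,3‑dicarboxylate
Product: 18 (1R,2R)‑1‑(6‑carboxy‑2‑oxo‑2H‑pyran‑3‑yl)‑6,7‑dihydroxy‑2‑(methoxycarbonyl)‑1,2‑dihydronaphthalene‑3‑carboxylic acid (target)
Conditions: BBr3 (8 equiv), CH2Cl2, −78 → 0 °C, argon; ice/H2O quench; reverse‑phase purification
Reagents that add atoms: none
Why: This is a Lewis‑acid ether/ester cleavage in which the chelating veratrole ethers (bromide SN2 at methyl) and the tert‑butyl esters (ionisation) fall at or below 0 °C well before the aliphatic methyl ester, the pyranone and cinnamate are inert to BBr3, and C1/C2 are not touched (trans is also the thermodynamic arrangement).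

## Compound list
1 | 2‑bromo‑4,5‑dimethoxybenzaldehyde | COc1cc(Br)c(C=O)cc1OC | starting material
2 | acrolein diethyl acetal | C=CC(OCC)OCC | starting material
3 | (E)‑2‑(3,3‑diethoxyprop‑1‑enyl)‑4,5‑dimethoxybenzaldehyde | CCOC(OCC)/C=C/c1cc(OC)c(OC)cc1C=O | intermediate (not isolated)
4 | (E)‑3‑(2‑formyl‑4,5‑dimethoxyphenyl)prop‑2‑enal | O=C/C=C/c1cc(OC)c(OC)cc1C=O | intermediate
5 | methyl 2‑hydroxy‑2‑methoxyacetate | COC(O)C(=O)OC | starting material
6 | tert‑butyl diethylphosphonoacetate | CCOP(=O)(CC(=O)OC(C)(C)C)OCC | starting material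
7 | methyl glyoxylate | O=CC(=O)OC | intermediate (not isolated)
8 | 1‑tert‑butyl 4‑methyl 2‑(diethoxyphosphoryl)but‑2‑enedioate, E/Z mixture | COC(=O)C=C(C(=O)OC(C)(C)C)P(=O)(OCC)OCC | intermediate
9 | oxalyl chloride | O=C(Cl)C(=O)Cl | starting material
10 | ethyl vinyl ether | C=COCC | starting material
11 | (E)‑4‑ethoxy‑2‑oxobut‑3‑enoyl chloride | CCO/C=C/C(=O)C(=O)Cl | intermediate (not isolated)
12 | tert‑butyl (E)‑4‑ethoxy‑2‑oxobut‑3‑enoate | CCO/C=C/C(=O)C(=O)OC(C)(C)C | intermediate
13 | extended Breslow intermediate (homoenolate) from the carbene and the enal CHO of 4, aryl CHO intact (carbene drawn without its configuration in 13–15) | O=Cc1cc(OC)c(OC)cc1/C=C/C(O)=C1N(c2c(C)cc(C)cc2C)N=C2COC3Cc4ccccc4C3N12 | intermediate (not isolated)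
14 | Michael adduct zwitterion: C1–C2 bond made, C1 set, C2 not yet defined, enol‑azolium plus phosphonoacetate carbanion at C3 | O=Cc1cc(OC)c(OC)cc1[C@H](C=C(O)c1[n+](-c2c(C)cc(C)cc2C)nc2COC3Cc4ccccc4C3n12)C(C(=O)OC)[C-](C(=O)OC(C)(C)C)P(=O)(OCC)OCC | intermediate (not isolated)
15 | azolium enolate of the ring‑closed 1,2‑dihydronaphthalene (after HWE), drawn 1,2‑trans | COC(=O)[C@H]1C(C(=O)OC(C)(C)C)=Cc2cc(OC)c(OC)cc2[C@@H]1C=C([O-])c1[n+](-c2c(C)cc(C)cc2C)nc2COC3Cc4ccccc4C3n12 | intermediate (not isolated)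
16 | 4'‑ethoxy‑3',4'‑dihydro‑2‑pyranone cycloadduct (C3', C4' undefined, both are lost) | COC(=O)[C@H]1C(C(=O)OC(C)(C)C)=Cc2cc(OC)c(OC)cc2[C@@H]1C1C(OCC)C=C(C(=O)OC(C)(C)C)OC1=O | intermediate (not isolated)
17 | 3‑tert‑butyl 2‑methyl (1R,2R)‑1‑[6‑(tert‑butoxycarbonyl)‑2‑oxo‑2H‑pyran‑3‑yl]‑6,7‑dimethoxy‑1,2‑dihydronaphthalene‑2,3‑dicarboxylate | COC(=O)[C@H]1C(C(=O)OC(C)(C)C)=Cc2cc(OC)c(OC)cc2[C@@H]1c1ccc(C(=O)OC(C)(C)C)oc1=O | intermediate
18 | (1R,2R)‑1‑(6‑carboxy‑2‑oxo‑2H‑pyran‑3‑yl)‑6,7‑dihydroxy‑2‑(methoxycarbonyl)‑1,2‑dihydronaphthalene‑3‑carboxylic acid | COC(=O)[C@H]1C(C(=O)O)=Cc2cc(O)c(O)cc2[C@@H]1c1ccc(C(=O)O)oc1=O | target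

## Count and risks
Total steps: 5. Longest linear sequence: 3 (steps 1, 4, 5).

**Step 4 (most likely to fail).** There are four main failure modes:
- β‑protonation of 13, followed by a plain [4+2] with 12 or an intramolecular aldol;
- attack of 13 on 12 instead of 8;
- C‑acylation of the carbanion in 14 to give a cyclopentanone;
- capture of the carbene by 8.

The fallback sets out from 4 and 8 and splits the cascade into two two‑component reactions. The same triazolium tetrafluoroborate and DBU are used in THF–H2O (20:1) without 12. The C1–C2 homoenolate addition and the HWE closure run as before, and water hydrolyses the acyl azolium. This gives [(1R,2R)‑3‑(tert‑butoxycarbonyl)‑6,7‑dimethoxy‑2‑(methoxycarbonyl)‑1,2‑dihydronaphthalen‑1‑yl]acetic acid F1. CDI converts it into the corresponding 1‑acylimidazole F2. With the same triazolium salt, catalytic DBU and 12 as the only electrophile, F2 re‑enters as 15 and passes through 16. The fallback comes back to the route at 17.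

**Step 5.** The C2 methyl ester may be partly lost. The fallback sets out from 17 and rebuilds the ester rather than preserving it. Exhaustive dealkylation (excess BBr3, rt) gives (1R,2R)‑1‑(6‑carboxy‑2‑oxo‑2H‑pyran‑3‑yl)‑6,7‑dihydroxy‑1,2‑dihydronaphthalene‑2,3‑dicarboxylic acid F3. A chemoselective Fischer esterification (MeOH, cat. H2SO4, rt) then esterifies only the non‑conjugated C2 acid. The cinnamic‑type and pyranone acids react much more slowly. The fallback comes back at 18.

**Step 2.** HWE‑type loss of phosphate, or oligomerisation of the triply activated alkene, may erode the yield. The fallback sets out from 6 and avoids any aldehyde. Alkylation with methyl bromoacetate (NaH, THF) gives 1‑tert‑butyl 4‑methyl 2‑(diethoxyphosphoryl)butanedioate F4. Selenenylation of its anion (NaH, PhSeCl) gives 1‑tert‑butyl 4‑methyl 2‑(diethoxyphosphoryl)‑2‑(phenylselanyl)butanedioate F5. Oxidation with H2O2 triggers selenoxide syn‑elimination. The fallback comes back at 8.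

## Further compounds
F1 | step 4 | [(1R,2R)‑3‑(tert‑butoxycarbonyl)‑6,7‑dimethoxy‑2‑(methoxycarbonyl)‑1,2‑dihydronaphthalen‑1‑yl]acetic acid | COC(=O)[C@H]1C(C(=O)OC(C)(C)C)=Cc2cc(OC)c(OC)cc2[C@@H]1CC(=O)O
F2 | step 4 | 1‑acylimidazole of F1 | COC(=O)[C@H]1C(C(=O)OC(C)(C)C)=Cc2cc(OC)c(OC)cc2[C@@H]1CC(=O)n1ccnc1
F3 | step 5 | (1R,2R)‑1‑(6‑carboxy‑2‑oxo‑2H‑pyran‑3‑yl)‑6,7‑dihydroxy‑1,2‑dihydronaphthalene‑2,3‑dicarboxylic acid | OC(=O)[C@H]1C(C(=O)O)=Cc2cc(O)c(O)cc2[C@@H]1c1ccc(C(=O)O)oc1=O
F4 | step 2 | 1‑tert‑butyl 4‑methyl 2‑(diethoxyphosphoryl)butanedioate | COC(=O)CC(C(=O)OC(C)(C)C)P(=O)(OCC)OCC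
F5 | step 2 | 1‑tert‑butyl 4‑methyl 2‑(diethoxyphosphoryl)‑2‑(phenylselanyl)butanedioate | COC(=O)CC([Se]c1ccccc1)(C(=O)OC(C)(C)C)P(=O)(OCC)OCC
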